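# Fragransin B1 through a Petasis–Ferrier oxygen-to-carbon shift: design and route

## The problem

Fragransin B1 is a 2,5-diaryl-3,4-dimethyltetrahydrofuran: one oxolane ring with four contiguous stereocentres, two identical syringyl (4-hydroxy-3,5-dimethoxyphenyl) groups on C2 and C5, and two methyl groups on C3 and C4. The descriptors read (2S,3S,4R,5R): the aryl groups are cis to each other, the methyl groups are cis to each other, and each aryl is trans to the methyl next to it. A mirror plane passes through O1 and the C3–C4 bond, so the compound is meso; only relative configuration must be controlled and racemic intermediates suffice.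

The four centres are not equally demanding. C2 and C5 are benzylic ether carbons with electron-rich aryl groups. Acid opens them reversibly to benzylic cations, and the required arrangement (each aryl trans to its neighbouring methyl) is the thermodynamic one for a cis-dimethyl core, so these centres can be corrected at the end. C3 and C4 cannot be epimerised once the ring is saturated, so the cis relationship of the methyl groups is the one element that must be set kinetically.

The sensitive functions are the oxidisable syringyl phenols, carried as benzyl ethers to the last step, and the two ring benzylic C–O bonds. These are labile to strong acid, prone to hydrogenolysis when also allylic, and give cations that electron-rich arenes can trap.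

The feature that opens the key step is the oxidation pattern around O1. C2 carries O1 and an aryl group like the acetal carbon of an aromatic aldehyde. C5 carries O1 and an aryl group like the α-carbon of a mandelic acid. C4 is that acid's carboxyl carbon, and C3 with its methyl is an ethylidene carbon attached to it.

## Retrosynthesis

**17 from 16.** The two O–benzyl bonds are cut. Benzyl is chosen because it survives Me2AlCl, the titanium/zinc olefination reagent, organocerium addition and BF3·OEt2, and leaves by neutral hydrogenolysis. The forward step must cleave aryl benzyl ethers over Pd/C without touching the ring C–O bonds, which in bis(benzyl ether) 16 are benzylic but no longer allylic.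

**16 from 15.** No bond is cut; the configurations at C2 and C5 are reset. The precursor is the all-cis isomer 15, the isomer that hydrogenation delivers. Leaving the benzylic centres to a final acid equilibration means no earlier step has to control them. The forward step must ionise the benzylic C–O bonds reversibly without proton loss from the cation toward C3, which would scramble a methyl centre.

**15 from 14.** The C3–H and C4–H bonds are cut, giving the meso 2,5-dihydrofuran 14 with the double bond between the two methyl-bearing carbons. This placement was chosen against its two neighbours.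
- With the C4=C5 enol ether, the methyl on C3 and the aryl on C2 lie on opposite faces and compete for facial control. The wrong face gives a trans-dimethyl product that nothing can repair.
- With an exocyclic methylene on C4, hydrogen would arrive anti to the neighbouring aryl and also give trans-dimethyl.
- With C3=C4, syn addition can only give cis-dimethyl. Both aryl groups of 14 shield the same face, so both hydrogens come from the open one.

The forward step needs a catalyst that saturates a tetrasubstituted olefin without double-bond migration and without cleaving allylic benzylic ethers. This points to [Ir(cod)(PCy3)(py)]PF6 and away from palladium.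

**14 from 13 from 12.** The C4–CH3 bond is cut and the C3=C4 double bond is traced back to water, leading to tertiary alcohol 13 and ketone 12. The ketone carbon takes the second methyl directly. The forward reactions must add a methyl nucleophile without enolising a ketone that has an acidic benzylic α-hydrogen, then eliminate toward the methyl-bearing carbon only.

**12 from 11 (key disconnection).** The C2–C3 bond is cut and replaced by an acetal C–O bond, giving 4-ethylidene-1,3-dioxolane 11. Cutting O1–C5 instead would require a 5-endo oxa-Michael closure of a base-sensitive hydroxy enone. Cutting an aryl–carbon bond would require sp3–aryl coupling. The chosen cut exchanges a C–C bond for a C–O bond that forms by simple condensation, and joins the two syringyl halves first through oxygen, then through carbon. The forward step must ionise at the enol-ether oxygen and close a five-membered ring by enolate attack on the aryl oxocarbenium ion.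

**11 from 9 and 10.** The exocyclic C=C bond is cut to lactone-acetal 9 and 1,1-dibromoethane 10. A non-basic carbonyl olefination is needed because 9 has an acidic benzylic hydrogen. The olefin geometry does not matter, since the methyl centre ends up α to a ketone.

**9 from 5 and 7.** Both acetal C–O bonds are cut to mandelic acid 5 and aldehyde 7. The cis/trans ratio of 9 is unimportant because the acetal stereocentre is erased in the key step.

**5 from 3 from 1 and 2; 7 from 6.** The aryl–Cα bond of 3 is cut to 2,6-dimethoxyphenol 1 and glyoxylic acid 2. Para-hydroxyalkylation is the only ring substitution open to this phenol. The benzyl ethers of 5 (via ester 4) and 7 come from benzyl bromide; 7 from syringaldehyde 6.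

## Roads not taken

**Alternative 1: oxidative radical annulation of a keto ester with a propenyl arene.**
- *Cut:* C3–C4 and O1–C5.
- *Forward key step:* Mn(OAc)3 with Cu(OAc)2 oxidises keto ester A1 to an α-radical. This adds to propenyl arene A2, and the ketone oxygen captures the benzylic cation to give dihydrofuran A3.
- *Merits:* two simple components, ring and both aryl groups in one step, trans aryl/methyl from cation capture. This road reaches the heterocycle in fewer steps than the chosen plan.
- *Weak points:* A3 carries an ester where a methyl is needed, costing several reduction steps on a vinylogous carbonate. Its tetrasubstituted enol ether must be hydrogenated from the face anti to the methyl while the aryl on the neighbouring carbon shields that same face; the cis-dimethyl relationship is therefore not secured and cannot be repaired. The electron-rich olefin A2 is prone to oxidative dimerisation under a one-electron oxidant.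
- *Comparison:* the chosen plan is longer to the ring. Against that, its ring carbon arrives as a ketone that accepts the methyl directly, and its last olefin can be placed between the methyl carbons so that cis follows from syn addition.

**Alternative 2: twofold decarboxylative arylation of a meso diacid.**
- *Cut:* both C–aryl bonds.
- *Forward key step:* under visible light with Ir[dF(CF3)ppy]2(dtbbpy)PF6, NiCl2(dme) and 4,4'-di-tert-butyl-2,2'-bipyridine, both carboxyl groups of diacid A4 (from a 7-oxanorbornene precursor) are replaced by aryl groups from bromide A5. The product A6 is identical with compound 16.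
- *Merits:* the cis-dimethyl pair and its trans relation to the carboxyl carbons are fixed by the bicyclic precursor, with no dehydration or hydrogenation question. On this point the alternative is better than the chosen plan.
- *Weak points:* two radical couplings must succeed on one molecule, each competing with protodecarboxylation. A5 is an electron-rich bromide that adds slowly to nickel. Each new benzylic configuration rests on radical capture trans to the neighbouring methyl, or on the same final equilibration. Preparing A4 requires reducing an anhydride to two methyl groups.
- *Comparison:* the chosen plan makes no sp3–aryl bond at all, because both aryl carbons are bought at the aldehyde oxidation level, and each of its steps has a close stoichiometric precedent.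

**Alternative 3: thiocarbonyl ylide cycloaddition as masked cis-dimethylation.**
- *Cut:* both C–CH3 bonds, traced back to the ring bonds of a fused thiolane.
- *Forward key step:* CsF releases a sulfur-centred 1,3-dipole from silyl sulfide A8. It adds across the double bond of butenolide A7, anti to the aryl group, to give A9. Desulfurisation with Raney Ni would unveil cis-dimethyl lactone A10. The second aryl group would then be added to the lactone carbonyl and the hemiketal reduced.
- *Merits:* cis-dimethyl comes from a suprafacial cycloaddition, as secure as in alternative 2 and more secure than a dehydration/hydrogenation pair. The lactone end game is standard for this lignan class.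
- *Weak points:* Raney Ni threatens the benzylic lactone C–O bond and the benzyl ether. A7 has an acidic γ-hydrogen that basic fluoride can remove. The two identical aryl groups enter by unrelated chemistry. Oxocarbenium reduction first places the new aryl cis to its neighbouring methyl, so the same acid equilibration is needed.
- *Comparison:* length is comparable. The chosen plan avoids sulfur and organometallic addition to a lactone, and uses the symmetry of the target by drawing both halves from syringyl C1 building blocks.

Key step: step 6

## The route

Assumption: the target is achiral (meso), so every chiral intermediate is the racemate; descriptors give relative configuration and each SMILES shows one enantiomer.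

Step 1
Reactants: 1 2,6-dimethoxyphenol; 2 glyoxylic acid
Product: 3 rac-2-hydroxy-2-(4-hydroxy-3,5-dimethoxyphenyl)acetic acid
Conditions: glyoxylic acid (50% aq.), NaOH, H2O, 0 °C → rt; then HCl to pH 1
Reagents that add atoms: none
Why: Electrophilic aromatic hydroxyalkylation of the phenoxide by glyoxylate; both ortho positions carry methoxy groups, so only the para position can react and the mandelic acid skeleton of one half should form directly.

Step 2
Reactants: 3 rac-2-hydroxy-2-(4-hydroxy-3,5-dimethoxyphenyl)acetic acid
Product: 5 rac-2-[4-(benzyloxy)-3,5-dimethoxyphenyl]-2-hydroxyacetic acid, via benzyl ester 4 (not isolated)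
Conditions: BnBr (2.2 equiv), K2CO3, DMF, 50 °C; then LiOH, MeOH/H2O, rt; HCl work-up
Reagents that add atoms: benzyl bromide, BrCc1ccccc1
Why: Williamson alkylation under carbonate benzylates phenoxide and carboxylate but not the secondary alcohol; saponification then cleaves only the ester.

Step 3
Reactants: 6 syringaldehyde
Product: 7 4-(benzyloxy)-3,5-dimethoxybenzaldehyde
Conditions: BnBr, K2CO3, DMF, 60 °C
Reagents that add atoms: benzyl bromide, BrCc1ccccc1
Why: Williamson ether synthesis on a phenoxide; the aldehyde is inert to these conditions.

Step 4
Reactants: 5 rac-2-[4-(benzyloxy)-3,5-dimethoxyphenyl]-2-hydroxyacetic acid; 7 4-(benzyloxy)-3,5-dimethoxybenzaldehyde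
Product: 9 rac-(2S,5S)-2,5-bis[4-(benzyloxy)-3,5-dimethoxyphenyl]-1,3-dioxolan-4-one (2,5-cis), via bis(trimethylsilyl) derivative 8 (not isolated)
Conditions: HMDS, TMSCl (cat.), THF, rt; evaporate; then 7, TMSOTf (10 mol %), CH2Cl2, −78 °C; pyridine quench
Reagents that add atoms: none
Why: Silyl-mediated acetalisation of an aldehyde with a bis-silylated α-hydroxy acid at low temperature, driven by loss of hexamethyldisiloxane; the cis isomer with both aryl groups pseudo-equatorial should predominate, and any trans isomer is carried on because the acetal centre is erased in step 6.

Step 5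
Reactants: 9 rac-(2S,5S)-2,5-bis[4-(benzyloxy)-3,5-dimethoxyphenyl]-1,3-dioxolan-4-one; 10 1,1-dibromoethane
Product: 11 rac-(2S,5S,Z)-2,5-bis[4-(benzyloxy)-3,5-dimethoxyphenyl]-4-ethylidene-1,3-dioxolane (2,5-cis; methyl cis to O3)
Conditions: CH3CHBr2, Zn, TiCl4, TMEDA, PbCl2 (cat.), THF, 0 °C → rt; Et3N/aq. K2CO3 work-up
Reagents that add atoms: none
Why: Takai–Utimoto alkylidenation of an ester-type carbonyl by a non-basic low-valent titanium/zinc gem-dimetal reagent, which leaves the acidic benzylic hydrogen alone; the (Z)-enol ether with the methyl turned away from the C5 aryl is expected, and the geometry is not critical.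

Step 6
Reactants: 11 rac-(2S,5S,Z)-2,5-bis[4-(benzyloxy)-3,5-dimethoxyphenyl]-4-ethylidene-1,3-dioxolane
Product: 12 rac-(2S,4R,5S)-2,5-bis[4-(benzyloxy)-3,5-dimethoxyphenyl]-4-methyloxolan-3-one (aryl groups cis; methyl trans to the neighbouring aryl)
Conditions: Me2AlCl (2.5 equiv), CH2Cl2, −78 → 0 °C; aq. NaHCO3 quench
Reagents that add atoms: none
Why: Me2AlCl binds the enol-ether oxygen of 11 and cleaves its bond to the acetal carbon, giving an aluminium enolate and an aryl-stabilised oxocarbenium ion that remain tethered through O1 and the mandelic carbon. The enolate carbon then attacks the oxocarbenium carbon, forming the C2–C3 bond of the target (C4–C5 in the numbering of 12) and converting the dioxolane into the oxolan-3-one, a formal 1,3 shift from oxygen to carbon. This is a Petasis–Ferrier rearrangement; the closest known reaction type is the aluminium-promoted rearrangement of 4-alkylidene-1,3-dioxolanes to tetrahydrofuran-3-ones and of the homologous dioxanes to tetrahydropyranones. The single ring closes in an aldol-type 5-(enolendo)-endo-trig mode, formally disfavoured by Baldwin's rules but documented for this substrate class, where the cationic electrophile and the short tether compensate. The new aryl-bearing stereocentre is set relative to the retained mandelic carbon through an envelope transition state with both aryl groups pseudo-equatorial, which gives the 2,5-cis ring. The new methyl-bearing stereocentre is set in the same transition state and, being α to the ketone, can equilibrate to the arrangement trans to the neighbouring aryl. The step needs ionisation at the enol-ether oxygen and not at O1; this is secured because only that cleavage releases an enolate as leaving group while the 4-benzyloxy-3,5-dimethoxyphenyl group stabilises the cation. Low temperature and a short contact time should limit β-elimination of O1 from the product.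

Step 7
Reactants: 12 rac-(2S,4R,5S)-2,5-bis[4-(benzyloxy)-3,5-dimethoxyphenyl]-4-methyloxolan-3-one
Product: 13 rac-(2S,3S,4R,5S)-2,5-bis[4-(benzyloxy)-3,5-dimethoxyphenyl]-3,4-dimethyloxolan-3-ol (both methyl groups on the face opposite the aryl groups; hydroxyl on the aryl face)
Conditions: MeMgBr, CeCl3, THF, −78 °C; aq. NH4Cl
Reagents that add atoms: methylmagnesium bromide, C[Mg]Br
Why: Organocerium 1,2-addition, whose low basicity suppresses enolisation at the acidic benzylic α-carbon and ring opening by β-elimination; the methyl should enter anti to the neighbouring aryl group, on the face that carries only the small α-methyl, which places the hydroxyl syn to the hydrogen on the methyl-bearing carbon.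

Step 8
Reactants: 13 rac-(2S,3S,4R,5S)-2,5-bis[4-(benzyloxy)-3,5-dimethoxyphenyl]-3,4-dimethyloxolan-3-ol
Product: 14 cis-2,5-bis[4-(benzyloxy)-3,5-dimethoxyphenyl]-3,4-dimethyl-2,5-dihydrofuran (meso)
Conditions: Burgess reagent (methyl N-(triethylammoniosulfonyl)carbamate), toluene, 60 °C
Reagents that add atoms: none
Why: Burgess dehydration is a syn (Ei) elimination through the sulfamate ester; in 13 the ring hydrogen syn to the hydroxyl is the one on the methyl-bearing carbon, while the benzylic α-oxy hydrogen is anti, so the tetrasubstituted ring olefin (Zaitsev) is expected over the enol ether, with the exocyclic olefin as the likely minor isomer.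

Step 9
Reactants: 14 cis-2,5-bis[4-(benzyloxy)-3,5-dimethoxyphenyl]-3,4-dimethyl-2,5-dihydrofuran
Product: 15 (2S,3R,4S,5R)-2,5-bis[4-(benzyloxy)-3,5-dimethoxyphenyl]-3,4-dimethyloxolane (all-cis, meso)
Conditions: H2 (1–5 bar), [Ir(cod)(PCy3)(py)]PF6 (5 mol %), CH2Cl2, rt
Reagents that add atoms: none
Why: Homogeneous hydrogenation of a tetrasubstituted olefin by a cationic iridium catalyst that adds H2 strictly syn and neither migrates the double bond nor cleaves benzyl ethers; syn addition fixes the cis-dimethyl relationship whatever the face, and the two aryl groups direct both hydrogens to the open face, giving the all-cis isomer.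

Step 10
Reactants: 15 (2S,3R,4S,5R)-2,5-bis[4-(benzyloxy)-3,5-dimethoxyphenyl]-3,4-dimethyloxolane
Product: 16 (2S,3S,4R,5R)-2,5-bis[4-(benzyloxy)-3,5-dimethoxyphenyl]-3,4-dimethyloxolane (Fragransin B1 bis(benzyl ether), meso)
Conditions: BF3·OEt2 (0.3 equiv), CH2Cl2, −20 → 0 °C
Reagents that add atoms: none
Why: Lewis-acid-promoted reversible heterolysis of each benzylic C–O bond to a ring-opened benzylic cation and reclosure (SN1-type epimerisation) lets C2 and C5 reach the thermodynamic arrangement with each aryl trans to its neighbouring methyl; the methyl-bearing centres are not involved.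

Step 11
Reactants: 16 (2S,3S,4R,5R)-2,5-bis[4-(benzyloxy)-3,5-dimethoxyphenyl]-3,4-dimethyloxolane
Product: 17 Fragransin B1, (2S,3S,4R,5R)-2,5-bis(4-hydroxy-3,5-dimethoxyphenyl)-3,4-dimethyloxolane (meso)
Conditions: H2 (1 atm), Pd/C, EtOAc/EtOH, rt
Reagents that add atoms: none
Why: Hydrogenolysis of aryl benzyl ethers over palladium on carbon; the ring C–O bonds are benzylic but not allylic and part of a dialkyl ether, and should survive neutral conditions at short reaction time.

## Compound list

1 | 2,6-dimethoxyphenol | COc1cccc(OC)c1O | starting material
2 | glyoxylic acid | O=CC(=O)O | starting material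
3 | rac-2-hydroxy-2-(4-hydroxy-3,5-dimethoxyphenyl)acetic acid | COc1cc([C@H](O)C(=O)O)cc(OC)c1O | intermediate
4 | rac-benzyl 2-[4-(benzyloxy)-3,5-dimethoxyphenyl]-2-hydroxyacetate | COc1cc([C@H](O)C(=O)OCc2ccccc2)cc(OC)c1OCc1ccccc1 | intermediate (not isolated)
5 | rac-2-[4-(benzyloxy)-3,5-dimethoxyphenyl]-2-hydroxyacetic acid | COc1cc([C@H](O)C(=O)O)cc(OC)c1OCc1ccccc1 | intermediate
6 | syringaldehyde | COc1cc(C=O)cc(OC)c1O | starting material
7 | 4-(benzyloxy)-3,5-dimethoxybenzaldehyde | COc1cc(C=O)cc(OC)c1OCc1ccccc1 | intermediate
8 | rac-trimethylsilyl 2-[4-(benzyloxy)-3,5-dimethoxyphenyl]-2-(trimethylsilyloxy)acetate | COc1cc([C@H](O[Si](C)(C)C)C(=O)O[Si](C)(C)C)cc(OC)c1OCc1ccccc1 | intermediate (not isolated)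
9 | rac-(2S,5S)-2,5-bis[4-(benzyloxy)-3,5-dimethoxyphenyl]-1,3-dioxolan-4-one (cis) | O=C1O[C@@H](c2cc(OC)c(OCc3ccccc3)c(OC)c2)O[C@H]1c1cc(OC)c(OCc2ccccc2)c(OC)c1 | intermediate
10 | 1,1-dibromoethane | CC(Br)Br | starting material
11 | rac-(2S,5S,Z)-2,5-bis[4-(benzyloxy)-3,5-dimethoxyphenyl]-4-ethylidene-1,3-dioxolane (cis) | C/C=C1\O[C@@H](c2cc(OC)c(OCc3ccccc3)c(OC)c2)O[C@H]1c1cc(OC)c(OCc2ccccc2)c(OC)c1 | intermediate
12 | rac-(2S,4R,5S)-2,5-bis[4-(benzyloxy)-3,5-dimethoxyphenyl]-4-methyloxolan-3-one | COc1cc([C@H]2O[C@@H](c3cc(OC)c(OCc4ccccc4)c(OC)c3)C(=O)[C@@H]2C)cc(OC)c1OCc1ccccc1 | intermediate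
13 | rac-(2S,3S,4R,5S)-2,5-bis[4-(benzyloxy)-3,5-dimethoxyphenyl]-3,4-dimethyloxolan-3-ol | COc1cc([C@H]2O[C@@H](c3cc(OC)c(OCc4ccccc4)c(OC)c3)[C@@](C)(O)[C@@H]2C)cc(OC)c1OCc1ccccc1 | intermediate
14 | cis-2,5-bis[4-(benzyloxy)-3,5-dimethoxyphenyl]-3,4-dimethyl-2,5-dihydrofuran (meso) | COc1cc([C@H]2O[C@@H](c3cc(OC)c(OCc4ccccc4)c(OC)c3)C(C)=C2C)cc(OC)c1OCc1ccccc1 | intermediate
15 | (2S,3R,4S,5R)-2,5-bis[4-(benzyloxy)-3,5-dimethoxyphenyl]-3,4-dimethyloxolane (all-cis, meso) | COc1cc([C@H]2O[C@@H](c3cc(OC)c(OCc4ccccc4)c(OC)c3)[C@@H](C)[C@H]2C)cc(OC)c1OCc1ccccc1 | intermediate
16 | (2S,3S,4R,5R)-2,5-bis[4-(benzyloxy)-3,5-dimethoxyphenyl]-3,4-dimethyloxolane (meso) | COc1cc([C@H]2O[C@@H](c3cc(OC)c(OCc4ccccc4)c(OC)c3)[C@H](C)[C@@H]2C)cc(OC)c1OCc1ccccc1 | intermediate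
17 | Fragransin B1, (2S,3S,4R,5R)-2,5-bis(4-hydroxy-3,5-dimethoxyphenyl)-3,4-dimethyloxolane (meso) | COc1cc([C@H]2O[C@@H](c3cc(OC)c(O)c(OC)c3)[C@H](C)[C@@H]2C)cc(OC)c1O | target

## Step count and risk

Total: 11 steps. Longest linear sequence: 10 steps (steps 1, 2 and 4–11, from 2,6-dimethoxyphenol); step 3 is the only branch.

**Step 6 (key step).** The ring-opened zwitterion may fail to close, because the 5-(enolendo)-endo-trig geometry is strained. It could instead lose the aldehyde component by cleavage of the second C–O bond, since the mandelic carbon also carries a cation-stabilising aryl group. The ketone, once formed, could ring-open by β-elimination of O1 on prolonged contact with the Lewis acid, and methyl transfer from aluminium to the oxocarbenium ion is also conceivable. The fallback sets out from 11 and changes the terminating event. With iBu3Al in CH2Cl2 the rearrangement is followed at once by hydride transfer from an isobutyl group to the aluminium-bound carbonyl, a variant documented for 4-methylene-1,3-dioxolanes. This gives rac-2,5-cis-2,5-bis[4-(benzyloxy)-3,5-dimethoxyphenyl]-4-methyloxolan-3-ol F1 (either carbinol epimer serves) and withdraws the ketone from the reversible pathways. Oxidation of F1 with Dess–Martin periodinane returns to the route at 12.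

**Step 5.** Titanium and zinc halides may open the electron-rich aryl acetal or the lactone before olefination, or the carbonyl may be reduced without C=C formation. The fallback sets out from 9 and uses a modified Julia olefination, known to convert lactones into exocyclic enol ethers. LiN(SiMe3)2 is added at −78 °C to a mixture of 9 and 2-(ethylsulfonyl)-1,3-benzothiazole to give the hemiketal sulfone adduct F2. DBU then triggers Smiles rearrangement and loss of SO2 and benzothiazolone, returning to the route at 11.

**Step 8.** Loss of regiocontrol in the dehydration is the main danger. The outcome depends on the facial selectivity of step 7: the epimeric alcohol has its syn hydrogen on the benzylic carbon and would give the enol ether. Elimination into the methyl group gives the exocyclic olefin. Ionisation of the sulfamate instead of concerted elimination opens the way to hydride or aryl shifts toward the oxygen-stabilised position. Only 14 guarantees cis-dimethyl in step 9. The fallback sets out from 13 and makes the regiochemistry irrelevant. The unseparated olefin mixture is oxidised with DDQ to 2,5-bis[4-(benzyloxy)-3,5-dimethoxyphenyl]-3,4-dimethylfuran F3, on which all isomers converge. Hydrogenation of F3 over Rh/Al2O3 (EtOAc, moderate pressure) adds hydrogen to one face of the planar ring and returns to the route at all-cis 15. This costs one extra step and no longer uses the stereochemistry built in step 6.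

**Step 9.** Acidic iridium hydride species may ionise the doubly activated (allylic and benzylic) C–O bonds of 14 before the hindered olefin is reduced, leading to ring opening or aromatisation. The fallback sets out from 14 and uses hydrogen-atom-transfer hydrogenation (Mn(dpm)3, PhSiH3, tert-butyl hydroperoxide, isopropanol, rt), a neutral radical process known for tetrasubstituted olefins. Stereocontrol no longer rests on syn addition but on the two cis aryl groups, which should direct both hydrogen atoms to the open face and return to the route at 15. This fallback makes no new compound (F0).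

**Step 10.** Equilibration may stall, because the 4-benzyloxy group is twisted out of conjugation by its two methoxy neighbours and stabilises the cation less than a free para-hydroxyl would. If pushed, it may leak into proton loss from the ring-opened cation toward the methyl-bearing carbon; re-protonation then scrambles that centre toward the trans-dimethyl series. Friedel–Crafts capture of the cation by an arene is a further risk. The fallback sets out from 15 and changes the ionising species. Debenzylation first (H2, Pd/C, EtOAc/EtOH) gives all-cis (2S,3R,4S,5R)-2,5-bis(4-hydroxy-3,5-dimethoxyphenyl)-3,4-dimethyloxolane F4. Its free para-hydroxyl groups allow ring opening through a p-quinone-methide-type cation under much milder protic acid (catalytic CF3CO2H, CH2Cl2, 0 °C). Equilibration of F4 then comes back to the route directly at 17.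

## Further compounds

F1 | step 6 | rac-2,5-cis-2,5-bis[4-(benzyloxy)-3,5-dimethoxyphenyl]-4-methyloxolan-3-ol (carbinol centre as formed, either epimer) | COc1cc([C@H]2O[C@@H](c3cc(OC)c(OCc4ccccc4)c(OC)c3)C(O)[C@@H]2C)cc(OC)c1OCc1ccccc1
F2 | step 5 | rac-4-[1-(1,3-benzothiazol-2-ylsulfonyl)ethyl]-2,5-cis-2,5-bis[4-(benzyloxy)-3,5-dimethoxyphenyl]-1,3-dioxolan-4-ol (new centres as formed) | CC(C1(O)O[C@@H](c2cc(OC)c(OCc3ccccc3)c(OC)c2)O[C@H]1c1cc(OC)c(OCc2ccccc2)c(OC)c1)S(=O)(=O)c1nc2ccccc2s1
F3 | step 8 | 2,5-bis[4-(benzyloxy)-3,5-dimethoxyphenyl]-3,4-dimethylfuran | Cc1c(-c2cc(OC)c(OCc3ccccc3)c(OC)c2)oc(-c2cc(OC)c(OCc3ccccc3)c(OC)c2)c1C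
F0 | step 9 | none | none
F4 | step 10 | (2S,3R,4S,5R)-2,5-bis(4-hydroxy-3,5-dimethoxyphenyl)-3,4-dimethyloxolane (all-cis, meso) | COc1cc([C@H]2O[C@@H](c3cc(OC)c(O)c(OC)c3)[C@@H](C)[C@H]2C)cc(OC)c1O
A1 | alternative 1 | ethyl 3-[4-(benzyloxy)-3,5-dimethoxyphenyl]-3-oxopropanoate | CCOC(=O)CC(=O)c1cc(OC)c(OCc2ccccc2)c(OC)c1
A2 | alternative 1 | 2-(benzyloxy)-1,3-dimethoxy-5-[(E)-prop-1-enyl]benzene | C/C=C/c1cc(OC)c(OCc2ccccc2)c(OC)c1
A3 | alternative 1 | ethyl trans-2,5-bis[4-(benzyloxy)-3,5-dimethoxyphenyl]-4-methyl-4,5-dihydrofuran-3-carboxylate | CCOC(=O)C1=C(c2cc(OC)c(OCc3ccccc3)c(OC)c2)O[C@@H](c2cc(OC)c(OCc3ccccc3)c(OC)c2)[C@@H]1C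
A4 | alternative 2 | meso-3,4-dimethyloxolane-2,5-dicarboxylic acid (carboxyls cis, methyls cis, each carboxyl trans to its neighbouring methyl) | OC(=O)[C@H]1O[C@@H](C(=O)O)[C@H](C)[C@@H]1C
A5 | alternative 2 | 2-(benzyloxy)-5-bromo-1,3-dimethoxybenzene | COc1cc(Br)cc(OC)c1OCc1ccccc1
A6 | alternative 2 | Fragransin B1 bis(benzyl ether) (same compound as 16) | COc1cc([C@H]2O[C@@H](c3cc(OC)c(OCc4ccccc4)c(OC)c3)[C@H](C)[C@@H]2C)cc(OC)c1OCc1ccccc1
A7 | alternative 3 | rac-5-[4-(benzyloxy)-3,5-dimethoxyphenyl]furan-2(5H)-one | O=C1O[C@@H](c2cc(OC)c(OCc3ccccc3)c(OC)c2)C=C1
A8 | alternative 3 | chloromethyl (trimethylsilyl)methyl sulfide | C[Si](C)(C)CSCCl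
A9 | alternative 3 | rac-cis-fused 3-[4-(benzyloxy)-3,5-dimethoxyphenyl]tetrahydrothieno[3,4-c]furan-1-one (aryl trans to the thiolane ring) | O=C1O[C@@H](c2cc(OC)c(OCc3ccccc3)c(OC)c2)[C@@H]2CSC[C@H]12
A10 | alternative 3 | rac-5-[4-(benzyloxy)-3,5-dimethoxyphenyl]-3,4-cis-dimethyloxolan-2-one (aryl trans to the neighbouring methyl) | O=C1O[C@@H](c2cc(OC)c(OCc3ccccc3)c(OC)c2)[C@H](C)[C@@H]1C
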